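- The trap is to carry cedar's percentages over to a heavier flask, as if every charge lost the same fraction in the same time.

| setting | cedar | maple | amber | blue | teal | ochre | green | violet |
|---|---|---|---|---|---|---|---|---|
| first end groups | 0.084 M | 1.1 M | 0.12 M | 0.80 M | 0.060 M | 0.20 M | 0.40 M | 0.30 M |
| gas | 75 mM (held) | 75 mM (held) | 75 mM (held) | 75 mM (held) | 75 mM (held) | 75 mM (held) | 75 mM (held) | 75 mM (held) |
| remark | run made earlier | run made earlier |  |  |  |  |  |  |
| time |  |  | 2.5 min | 2.5 min | 2.5 min | 2.5 min | 2.5 min | 2.5 min |

| run | time / s | links / % | first end groups / % |
|---|---|---|---|
| cedar | 10.0 | 2 | 92 |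
| cedar | 20.0 | 7 | 81 |
| cedar | 30.0 | 10 | 67 |
| cedar | 40.0 | 19 | 51 |
| cedar | 50.0 | 19 | 39 |
| cedar | 60.0 | 21 | 27 |
| cedar | 80.0 | 27 | 12 |
| maple | 10.0 | 1 | 96 |
| maple | 15.0 | 0 | 97 |
| maple | 20.0 | 0 | 95 |
| maple | 30.0 | 0 | 90 |
| maple | 50.0 | 4 | 82 |
| maple | 80.0 | 1 | 70 |

(each reading ± 1.5 percentage points)

- percentages count the first end groups that a species holds: one side product counts as two
- at the start none of second end groups is dissolved
- the numbers in the tables scatter with a standard deviation of 1.5 percentage points
- candidate steps: first end groups + second end groups -> links + released group; gas <-> second end groups; first end groups + links -> side product; links <-> isomer of the product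

* ranking by amount of links, in percent of the first end groups charged, from high to low, at 2.5 min (amber / blue / teal / ochre / green / violet)
* the amount of links, in percent of the first end groups charged of the flask you put first, at 2.5 min
* the amount of links, in percent of the first end groups charged of the flask you put last, at 2.5 min

- So work with the fraction left. Maple loses 0.240 min⁻¹ of its charge between 30.0 s and 80.0 s, and the part from 30.0 s to 50.0 s gives 0.240 min⁻¹, so maple's readings show no slowing over that stretch.
- But is that a property of maple or of the gas? Between 30.0 s and 40.0 s, the readings of cedar show a loss of 0.960 min⁻¹, more than maple, although maple holds the larger charge. I therefore read the gas crossing over to second end groups as the rate-limiting step in maple: a steady supply shared out over the charge.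
- Call the amount of first end groups which maple's steady fall takes in the asked time the reach, 0.660 M. Where the reach is below the charge and the gas is held as in maple, my estimate of the fraction left is one minus reach over charge.
- The objection is cedar. Maple's fall, counted as an amount, comes to 419 % of cedar's charge by 80.0 s, yet cedar still shows 12 % left at its last reading. So in cedar the reach overshoots what was taken.
- In blue the reach is smaller than the charge, which gives an estimated 17.5 % left. But blue's charge is not far above the reach, and cedar showed an overshoot, so I take this as a low figure.
- The reach exceeds every other charge. Ranking by reach over charge, high to low, I would write teal, amber, ochre, violet, green, blue, with teal near the 27 % of links in cedar's last reading and blue within the 0 % to 4 % of maple's readings.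
- The forecast gives the same order, teal > amber > ochre > violet > green > blue, with 34 % (27 % to 41 %) on top and 1.2 % (0.7 % to 2.4 %) at the bottom: “Percent therefore falls with loading”.
- The flasks give teal > amber > ochre > violet > green > blue, with 32.2 % on top and 3.12 % at the bottom.

    first end groups + second end groups → links + released group (k = 0.770 M⁻¹ s⁻¹)
    gas ⇌ second end groups, rate k2*(csat - [second end groups]) (kL = 0.0310 s⁻¹)
    first end groups + links → side product (k = 0.240 M⁻¹ s⁻¹)
    links ⇌ isomer of the product (K = 1.60, k = 0.270 s⁻¹)

- Blue keeps 30 % of its first end groups at 2.50 min, where the reach left 17.5 %. The neighbour of blue charged with 2.0 M has a reach of 33.0 % of its charge, which leaves 67.0 %. That flask keeps 67 %, and its links stand at 0.341 %.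

The runs were computed with made-up constants; noise was put on by code.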